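**Retrosynthetic overview**

- The strategy rests on ring C, the central ring. It carries five contiguous oxygens on C1 (ether to ring B), C6 (ether to ring D), C5, C4 and C3, and a single hydrogen on C2. This maps onto the four carbons of a squarate (C1, C6, C5, C4) plus the two carbons of ethyl vinyl ether (C3, C2).
- Last disconnections: global cleavage of twelve methyl ethers and one ethyl ether, and before it the ring B–ring C ether, made by Ullmann coupling of the single free phenol of ring C (C1–OH) with a ring A–B aryl bromide.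
- Ring C is made by thermal ring expansion (Moore rearrangement) of a 2-aryloxy-4-(1-ethoxyvinyl)-3,4-dimethoxycyclobutenone that already carries rings D and E on the oxygen destined for C6.
- The cyclobutenone comes from squaric acid by way of its methyl ester chloride, the ring D–E phenol, 1-ethoxyvinyllithium and methyl triflate. The D–E phenol is made by Ullmann coupling then Dakin oxidation, and the A–B bromide by iridium C–H borylation then Chan–Lam coupling.
- Ring order: rings A, B, D and E are bought as benzenes; only ring C is constructed, in step 7.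

Key step: step 7

Remark: the target has no stereocentre; the cyclobutenone precursor of the key step has one quaternary stereocentre, which is formed as the racemate and is destroyed in the ring expansion, so no stereocontrol is needed. The four arene building blocks (4-bromo-3,5-dimethoxybenzaldehyde, 3,4,5-trimethoxyphenol, 1-bromo-2,3-dimethoxybenzene, 2,4,6-trimethoxyphenol) are taken as catalogue chemicals.

**Route**

Step 1
Reactants: 1 4-bromo-3,5-dimethoxybenzaldehyde; 2 3,4,5-trimethoxyphenol
Product: 3 3,5-dimethoxy-4-(3,4,5-trimethoxyphenoxy)benzaldehyde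
Conditions: CuI (10 mol%), picolinic acid (20 mol%), K3PO4, DMSO, 90 °C, argon
Reagents that add atoms: none
Why: Ullmann-type copper-catalysed diaryl ether synthesis, in which the bromide is activated by the para formyl group, the picolinic acid ligand tolerates the two ortho methoxy groups, and the phenol partner is unhindered and electron-rich.

Step 2
Reactants: 3 3,5-dimethoxy-4-(3,4,5-trimethoxyphenoxy)benzaldehyde
Product: 5 3,5-dimethoxy-4-(3,4,5-trimethoxyphenoxy)phenol, via aryl formate 4 (not isolated)
Conditions: mCPBA, CH2Cl2, 0 °C to rt; aq Na2S2O3/NaHCO3 wash; then K2CO3 (cat.), MeOH, rt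
Reagents that add atoms: meta-chloroperoxybenzoic acid, OOC(=O)c1cccc(Cl)c1
Why: Dakin-type Baeyer–Villiger oxidation, in which the electron-rich aryl group migrates in preference to hydrogen and mild methanolysis of the formate should release the phenol of ring D.

Step 3
Reactants: 6 squaric acid
Product: 7 3,4-dichlorocyclobut-3-ene-1,2-dione (squaryl dichloride)
Conditions: (COCl)2, DMF (cat.), CH2Cl2, 0 °C to rt
Reagents that add atoms: oxalyl chloride, O=C(Cl)C(Cl)=O
Why: Vilsmeier-type chlorination of a vinylogous carboxylic acid, the standard preparation of squaryl dichloride.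

Step 4
Reactants: 7 3,4-dichlorocyclobut-3-ene-1,2-dione
Product: 8 3-chloro-4-methoxycyclobut-3-ene-1,2-dione
Conditions: MeOH (1.0 equiv), Et2O, 0 °C to rt, N2 sweep
Reagents that add atoms: methanol, CO
Why: Vinylogous acyl substitution (addition–elimination) by one equivalent of methanol, which should stop at the ester chloride because this is less electrophilic than the dichloride.

Step 5
Reactants: 8 3-chloro-4-methoxycyclobut-3-ene-1,2-dione; 5 3,5-dimethoxy-4-(3,4,5-trimethoxyphenoxy)phenol
Product: 9 3-[3,5-dimethoxy-4-(3,4,5-trimethoxyphenoxy)phenoxy]-4-methoxycyclobut-3-ene-1,2-dione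
Conditions: 5, NaH, THF, 0 °C; then added to 8, THF, −78 to 0 °C
Reagents that add atoms: none
Why: Vinylogous acyl substitution in which the phenoxide attacks the chlorine-bearing carbon and expels chloride, a far better leaving group than methoxide, so the mixed aryl methyl squarate should form without scrambling.

Step 6
Reactants: 9 3-[3,5-dimethoxy-4-(3,4,5-trimethoxyphenoxy)phenoxy]-4-methoxycyclobut-3-ene-1,2-dione; 10 ethyl vinyl ether
Product: 13 2-[3,5-dimethoxy-4-(3,4,5-trimethoxyphenoxy)phenoxy]-4-(1-ethoxyvinyl)-3,4-dimethoxycyclobut-2-en-1-one (racemic), via 1-ethoxyvinyllithium 11 (not isolated), via lithium alkoxide 12 (not isolated)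
Conditions: 10, t-BuLi, THF, −78 to 0 °C; then 9, THF, −78 °C; then MeOTf, −78 to 0 °C; chromatography on Et3N-deactivated silica
Reagents that add atoms: methyl trifluoromethanesulfonate, COS(=O)(=O)C(F)(F)F
Why: 1,2-Addition of an organolithium to a squarate ester followed by O-methylation of the alkoxide; aryloxy is a weaker donor than methoxy, so the carbonyl vinylogous to it (the one next to the methoxy-bearing carbon) is the more electrophilic and should be attacked, and the new quaternary stereocentre forms as the racemate, which is lost in step 7.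

Step 7
Reactants: 13 2-[3,5-dimethoxy-4-(3,4,5-trimethoxyphenoxy)phenoxy]-4-(1-ethoxyvinyl)-3,4-dimethoxycyclobut-2-en-1-one (racemic)
Product: 16 2-[3,5-dimethoxy-4-(3,4,5-trimethoxyphenoxy)phenoxy]-5-ethoxy-3,4-dimethoxyphenol, via dienylketene 14 (not isolated), via cyclohexadienone 15 (not isolated)
Conditions: toluene (degassed), 110 °C, argon
Reagents that add atoms: none
Why: Heating should open the cyclobutenone by conrotatory four-electron electrocyclic cleavage of the bond between the carbonyl carbon and the sp3 carbon to give dienylketene 14, which closes by a disrotatory six-electron electrocyclisation between the ketene carbon and the terminal CH2 of the ethoxyvinyl group to dienone 15, and enolisation then gives phenol 16. The closest known reaction is the Moore rearrangement of squarate-derived 4-alkenyl-4-alkoxycyclobutenones to highly oxygenated phenols. Ring C is the only ring formed; it closes as a six-membered carbocycle through the six-electron electrocyclisation that makes the C1–C2 bond (ring C numbering), with aromatisation as the driving force. No stereocentre is created and the one in 13 disappears. The step needs torquoselectivity in the ring opening: the donor methoxy group on the sp3 carbon rotates outward, which turns the ethoxyvinyl group inward next to the ketene, so six-ring closure is the only pericyclic path open. The pattern of 16 (OH on C1, aryloxy on C6, H on C2) follows from the aryloxy group sitting on C2 of the cyclobutenone, as fixed in step 6.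

Step 8
Reactants: 17 1-bromo-2,3-dimethoxybenzene
Product: 19 (3-bromo-4,5-dimethoxyphenyl)boronic acid, via pinacol boronate 18 (not isolated)
Conditions: [Ir(OMe)(cod)]2 (1.5 mol%), 4,4'-di-tert-butyl-2,2'-bipyridine (3 mol%), B2pin2 (0.55 equiv), THF, 80 °C; then NaIO4, aq HCl, THF/H2O, rt
Reagents that add atoms: bis(pinacolato)diboron, CC1(C)OB(OC1(C)C)B1OC(C)(C)C(C)(C)O1; water, O
Why: Iridium-catalysed C–H borylation (Hartwig–Miyaura) is sterically controlled and in a 1,2,3-trisubstituted benzene should occur only at C5, the one C–H with no ortho substituent; the aryl bromide is tolerated and periodate cleavage of the pinacol ester gives the boronic acid in the same flask.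

Step 9
Reactants: 19 (3-bromo-4,5-dimethoxyphenyl)boronic acid; 20 2,4,6-trimethoxyphenol
Product: 21 1-bromo-2,3-dimethoxy-5-(2,4,6-trimethoxyphenoxy)benzene
Conditions: Cu(OAc)2 (20 mol%), pyridine, 4 Å molecular sieves, CH2Cl2, O2 (1 atm), rt
Reagents that add atoms: none
Why: Chan–Lam–Evans oxidative copper coupling forms the ring A–ring B ether at room temperature; 2,6-disubstituted phenols are competent partners, the boron-bearing carbon is unhindered, and the aryl bromide should not react under these conditions.

Step 10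
Reactants: 16 2-[3,5-dimethoxy-4-(3,4,5-trimethoxyphenoxy)phenoxy]-5-ethoxy-3,4-dimethoxyphenol; 21 1-bromo-2,3-dimethoxy-5-(2,4,6-trimethoxyphenoxy)benzene
Product: 22 1-[2,3-dimethoxy-5-(2,4,6-trimethoxyphenoxy)phenoxy]-2-[3,5-dimethoxy-4-(3,4,5-trimethoxyphenoxy)phenoxy]-5-ethoxy-3,4-dimethoxybenzene (fully O-alkylated pentamer)
Conditions: CuI (20 mol%), picolinic acid (40 mol%), K3PO4, DMSO, 100 °C, argon
Reagents that add atoms: none
Why: Ullmann-type copper-catalysed C–O coupling with picolinic acid, conditions developed for ortho-substituted phenols and aryl halides; 16 has a single free hydroxyl, so only the C1 oxygen of ring C can be arylated.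

Step 11
Reactants: 22 fully O-alkylated pentamer
Product: 23 CNP0228612.0 (target, thirteen free hydroxyl groups)
Conditions: BBr3 (excess, about 3 equiv per ether), CH2Cl2, −78 °C to rt; then ice-water, argon, EtOAc extraction
Reagents that add atoms: none
Why: Lewis-acid ether cleavage, in which BBr3 cleaves aryl methyl and aryl ethyl ethers by bromide attack at the alkyl carbon but leaves diaryl ethers intact, so all thirteen alkyl groups should be removed while the four diaryl ether bonds survive.

**Compound list**

1 | 4-bromo-3,5-dimethoxybenzaldehyde | COc1cc(C=O)cc(OC)c1Br | starting material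
2 | 3,4,5-trimethoxyphenol | COc1cc(O)cc(OC)c1OC | starting material
3 | 3,5-dimethoxy-4-(3,4,5-trimethoxyphenoxy)benzaldehyde | COc1cc(C=O)cc(OC)c1Oc1cc(OC)c(OC)c(OC)c1 | intermediate
4 | 3,5-dimethoxy-4-(3,4,5-trimethoxyphenoxy)phenyl formate | COc1cc(OC=O)cc(OC)c1Oc1cc(OC)c(OC)c(OC)c1 | intermediate
5 | 3,5-dimethoxy-4-(3,4,5-trimethoxyphenoxy)phenol | COc1cc(O)cc(OC)c1Oc1cc(OC)c(OC)c(OC)c1 | intermediate
6 | squaric acid | OC1=C(O)C(=O)C1=O | starting material
7 | 3,4-dichlorocyclobut-3-ene-1,2-dione | ClC1=C(Cl)C(=O)C1=O | intermediate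
8 | 3-chloro-4-methoxycyclobut-3-ene-1,2-dione | COC1=C(Cl)C(=O)C1=O | intermediate
9 | 3-[3,5-dimethoxy-4-(3,4,5-trimethoxyphenoxy)phenoxy]-4-methoxycyclobut-3-ene-1,2-dione | COC1=C(Oc2cc(OC)c(Oc3cc(OC)c(OC)c(OC)c3)c(OC)c2)C(=O)C1=O | intermediate
10 | ethyl vinyl ether | CCOC=C | starting material
11 | 1-ethoxyvinyllithium | [Li]C(=C)OCC | intermediate
12 | lithium 2-[3,5-dimethoxy-4-(3,4,5-trimethoxyphenoxy)phenoxy]-4-(1-ethoxyvinyl)-3-methoxy-1-oxocyclobut-2-en-4-olate (racemic) | [Li]OC1(C(=C)OCC)C(OC)=C(Oc2cc(OC)c(Oc3cc(OC)c(OC)c(OC)c3)c(OC)c2)C1=O | intermediate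
13 | 2-[3,5-dimethoxy-4-(3,4,5-trimethoxyphenoxy)phenoxy]-4-(1-ethoxyvinyl)-3,4-dimethoxycyclobut-2-en-1-one (racemic) | O=C1C(Oc2cc(OC)c(Oc3cc(OC)c(OC)c(OC)c3)c(OC)c2)=C(OC)C1(OC)C(OCC)=C | intermediate
14 | (3Z)-2-[3,5-dimethoxy-4-(3,4,5-trimethoxyphenoxy)phenoxy]-5-ethoxy-3,4-dimethoxyhexa-1,3,5-trien-1-one | O=C=C(Oc1cc(OC)c(Oc2cc(OC)c(OC)c(OC)c2)c(OC)c1)/C(OC)=C(OC)\C(OCC)=C | intermediate
15 | 2-[3,5-dimethoxy-4-(3,4,5-trimethoxyphenoxy)phenoxy]-5-ethoxy-3,4-dimethoxycyclohexa-2,4-dien-1-one | O=C1CC(OCC)=C(OC)C(OC)=C1Oc1cc(OC)c(Oc2cc(OC)c(OC)c(OC)c2)c(OC)c1 | intermediate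
16 | 2-[3,5-dimethoxy-4-(3,4,5-trimethoxyphenoxy)phenoxy]-5-ethoxy-3,4-dimethoxyphenol | Oc1cc(OCC)c(OC)c(OC)c1Oc1cc(OC)c(Oc2cc(OC)c(OC)c(OC)c2)c(OC)c1 | intermediate
17 | 1-bromo-2,3-dimethoxybenzene | COc1cccc(Br)c1OC | starting material
18 | 2-(3-bromo-4,5-dimethoxyphenyl)-4,4,5,5-tetramethyl-1,3,2-dioxaborolane | COc1cc(B2OC(C)(C)C(C)(C)O2)cc(Br)c1OC | intermediate
19 | (3-bromo-4,5-dimethoxyphenyl)boronic acid | COc1cc(B(O)O)cc(Br)c1OC | intermediate
20 | 2,4,6-trimethoxyphenol | COc1cc(OC)c(O)c(OC)c1 | starting material
21 | 1-bromo-2,3-dimethoxy-5-(2,4,6-trimethoxyphenoxy)benzene | COc1cc(OC)c(Oc2cc(OC)c(OC)c(Br)c2)c(OC)c1 | intermediate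
22 | 1-[2,3-dimethoxy-5-(2,4,6-trimethoxyphenoxy)phenoxy]-2-[3,5-dimethoxy-4-(3,4,5-trimethoxyphenoxy)phenoxy]-5-ethoxy-3,4-dimethoxybenzene | COc1cc(OC)c(Oc2cc(OC)c(OC)c(Oc3cc(OCC)c(OC)c(OC)c3Oc3cc(OC)c(Oc4cc(OC)c(OC)c(OC)c4)c(OC)c3)c2)c(OC)c1 | intermediate
23 | CNP0228612.0 | Oc1cc(O)c(Oc2cc(O)c(O)c(Oc3cc(O)c(O)c(O)c3Oc3cc(O)c(Oc4cc(O)c(O)c(O)c4)c(O)c3)c2)c(O)c1 | target

**Totals**

Total step count: 11. Longest linear sequence: 7 steps (steps 3, 4, 5, 6, 7, 10, 11 from squaric acid; equally steps 1, 2, 5, 6, 7, 10, 11).

**Steps most likely to fail**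

Step 6. The organolithium may discriminate poorly between the two carbonyl groups of the mixed squarate, or displace the aryloxide by conjugate addition–elimination, and so erode the regiochemistry on which ring C depends. The fallback sets out from 7 and two equivalents of 5 and removes the regiochemical question by symmetry.
- Sodium phenoxide of 5 (NaH, THF, −78 to 0 °C) with 7 should give the symmetrical diaryl squarate 3,4-bis[3,5-dimethoxy-4-(3,4,5-trimethoxyphenoxy)phenoxy]cyclobut-3-ene-1,2-dione F1, whose carbonyl groups are equivalent.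
- Addition of 11 and methylation with MeOTf as in step 6 should give 2,3-bis[3,5-dimethoxy-4-(3,4,5-trimethoxyphenoxy)phenoxy]-4-(1-ethoxyvinyl)-4-methoxycyclobut-2-en-1-one F2.
- In F2 only the aryloxy group on C3 is a vinylogous aryl ester; it should be exchanged for methoxy by addition–elimination (NaOMe (cat.), MeOH/THF, −20 °C), while the aryloxy on C2 is not activated.
- This comes back to the route at 13 and returns one equivalent of 5 for re-use.

Step 10. The coupling joins an electron-rich ortho-methoxy aryl bromide to a phenol flanked by a bulky aryloxy group, so slow oxidative addition, reduction of the bromide or oxidative loss of the phenol at 100 °C may prevail. The fallback sets out from 21 and changes to an oxidative coupling at room temperature.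
- Bromine–lithium exchange and borylation (n-BuLi, THF, −78 °C; B(OiPr)3; aqueous acid) should give [2,3-dimethoxy-5-(2,4,6-trimethoxyphenoxy)phenyl]boronic acid F3.
- Chan–Lam–Evans coupling of F3 with 16 (Cu(OAc)2, pyridine, 4 Å molecular sieves, CH2Cl2, air, rt) comes back to the route at 22.

Step 11. Cleavage of thirteen ethers in one operation may stop short at some positions, and the free polyphenol may be lost to air oxidation during isolation and chromatography. The fallback sets out from 22 and isolates the product as a stable derivative.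
- The crude material from the BBr3 treatment is peracetylated directly (Ac2O, pyridine, rt) to the tridecaacetate of the target F4, which is stable to air and silica and can be separated from partly dealkylated material.
- Acid methanolysis of F4 (HCl generated from AcCl in MeOH, rt, argon) then releases the polyphenol and comes back to the route at 23.

**Further compounds**

F1 | step 6 | 3,4-bis[3,5-dimethoxy-4-(3,4,5-trimethoxyphenoxy)phenoxy]cyclobut-3-ene-1,2-dione | O=C1C(=O)C(Oc2cc(OC)c(Oc3cc(OC)c(OC)c(OC)c3)c(OC)c2)=C1Oc1cc(OC)c(Oc2cc(OC)c(OC)c(OC)c2)c(OC)c1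
F2 | step 6 | 2,3-bis[3,5-dimethoxy-4-(3,4,5-trimethoxyphenoxy)phenoxy]-4-(1-ethoxyvinyl)-4-methoxycyclobut-2-en-1-one (racemic) | O=C1C(Oc2cc(OC)c(Oc3cc(OC)c(OC)c(OC)c3)c(OC)c2)=C(Oc2cc(OC)c(Oc3cc(OC)c(OC)c(OC)c3)c(OC)c2)C1(OC)C(OCC)=C
F3 | step 10 | [2,3-dimethoxy-5-(2,4,6-trimethoxyphenoxy)phenyl]boronic acid | COc1cc(OC)c(Oc2cc(OC)c(OC)c(B(O)O)c2)c(OC)c1
F4 | step 11 | tridecaacetate of CNP0228612.0 | CC(=O)Oc1cc(OC(C)=O)c(Oc2cc(OC(C)=O)c(OC(C)=O)c(Oc3cc(OC(C)=O)c(OC(C)=O)c(OC(C)=O)c3Oc3cc(OC(C)=O)c(Oc4cc(OC(C)=O)c(OC(C)=O)c(OC(C)=O)c4)c(OC(C)=O)c3)c2)c(OC(C)=O)c1
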